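**Strategy.** Both dihydrobenzofuran rings derive from one acid, (2S)-6-bromo-4-methoxy-2-(4-methoxyphenyl)-2,3-dihydrobenzofuran-3-carboxylic acid, made once by enantioselective Rh-carbene C–H insertion. The route rests on cutting the bond between C3 of the upper dihydrofuran ring and C6 of the lower benzofuran benzene ring, a carbon meta to both ring oxygens and so out of reach of Friedel–Crafts chemistry. The key step is an iron-catalysed decarboxylative arylation: the C3 redox-active ester gives a benzylic C3 radical, which the arylzinc of the lower half captures trans to the neighbouring C2 aryl group. The C3 carboxyl is a traceless handle, and the same ester is arylated twice. The styryl arm follows by Heck reaction.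

Key step: step 10

Remark: all phenols travel as methyl ethers; the 4-methoxybenzyl group introduced in step 1 is a skeletal unit (it becomes C2 and its aryl ring), and the C3 configuration of 8–11 is irrelevant because steps 9 and 10 erase it.

Step 1
Reactants: 1 4-bromo-2-fluoro-6-methoxybenzaldehyde; 2 4-methoxybenzyl alcohol
Product: 3 4-bromo-2-methoxy-6-[(4-methoxybenzyl)oxy]benzaldehyde
Conditions: NaH, THF/DMF, 0 °C to rt
Reagents that add atoms: none
Why: Nucleophilic aromatic substitution (addition–elimination): the alkoxide of 2 displaces the fluoride ortho to the formyl group, whereas the para bromide is a far poorer leaving group in SNAr.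

Step 2
Reactants: 3
Product: 4 1-{4-bromo-2-methoxy-6-[(4-methoxybenzyl)oxy]phenyl}-2,2,2-trichloroethanol (racemic)
Conditions: CHCl3, KOH/MeOH (sub-stoichiometric), DMF, −10 °C
Reagents that add atoms: chloroform, ClC(Cl)Cl
Why: Base-mediated addition of trichloromethanide to the aldehyde under non-acidic conditions; the racemic carbinol centre is destroyed in step 3.

Step 3
Reactants: 4
Product: 5 {4-bromo-2-methoxy-6-[(4-methoxybenzyl)oxy]phenyl}acetic acid
Conditions: NaBH4, NaOH, t-BuOH, 55 °C; then cold dilute acid to pH 4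
Reagents that add atoms: sodium hydroxide, [Na+].[OH-]
Why: Reductive Jocic–Reeve homologation: base closes the gem-dichloroepoxide, hydride opens it at the benzylic carbon and the resulting acyl chloride is hydrolysed to the one-carbon-extended acid, while the aryl bromide and the benzyl ether are inert.

Step 4
Reactants: 5
Product: 6 methyl {4-bromo-2-methoxy-6-[(4-methoxybenzyl)oxy]phenyl}acetate
Conditions: MeI, K2CO3, DMF, rt
Reagents that add atoms: iodomethane, CI
Why: SN2 O-alkylation of the carboxylate, chosen because it avoids acid and so spares the acid-labile 4-methoxybenzyl aryl ether.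

Step 5
Reactants: 6
Product: 7 methyl {4-bromo-2-methoxy-6-[(4-methoxybenzyl)oxy]phenyl}(diazo)acetate
Conditions: p-ABSA, DBU, MeCN, 0 °C to rt
Reagents that add atoms: 4-acetamidobenzenesulfonyl azide, CC(=O)Nc1ccc(cc1)S(=O)(=O)N=[N+]=[N-]
Why: Regitz diazo transfer to the DBU-generated enolate of the arylacetate.

Step 6
Reactants: 7
Product: 8 methyl (2S,3R)-6-bromo-4-methoxy-2-(4-methoxyphenyl)-2,3-dihydro-1-benzofuran-3-carboxylate (cis)
Conditions: Rh2(R-PTTL)4 (1 mol%), toluene, −60 °C
Reagents that add atoms: none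
Why: Intramolecular 1,5 C–H insertion of the Rh(II) aryl(ester)carbene into the doubly activated 4-methoxybenzylic ether C–H bond (the O-methyl C–H is much less reactive); the chiral carboxylate catalyst, whose antipode is chosen to give the 2S series, sets C2, and the concerted insertion should give the cis 2,3-relationship.

Step 7
Reactants: 8
Product: 10 (2S,3S)-6-bromo-4-methoxy-2-(4-methoxyphenyl)-2,3-dihydro-1-benzofuran-3-carboxylic acid, via trans methyl ester 9 (not isolated)
Conditions: NaOMe (cat.), MeOH, rt; then LiOH, THF/H2O, 40 °C; cold dilute HCl work-up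
Reagents that add atoms: lithium hydroxide, [Li+].[OH-]
Why: Methoxide epimerises C3 through the ester enolate to the more stable trans isomer without touching C2, and saponification then gives one crystalline acid that can be recrystallised to raise enantiopurity.

Step 8
Reactants: 10
Product: 11 4,5,6,7-tetrachloro-1,3-dioxoisoindolin-2-yl (2S,3S)-6-bromo-4-methoxy-2-(4-methoxyphenyl)-2,3-dihydro-1-benzofuran-3-carboxylate
Conditions: N-hydroxytetrachlorophthalimide, DIC, DMAP (cat.), CH2Cl2, rt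
Reagents that add atoms: N-hydroxytetrachlorophthalimide, ON1C(=O)c2c(Cl)c(Cl)c(Cl)c(Cl)c2C1=O
Why: Carbodiimide (Steglich-type) esterification to the redox-active N-acyloxyphthalimide that serves as radical precursor in steps 9 and 10.

Step 9
Reactants: 11; 12 (3,5-dimethoxyphenyl)magnesium chloride
Product: 14 (2S,3S)-6-bromo-3-(3,5-dimethoxyphenyl)-4-methoxy-2-(4-methoxyphenyl)-2,3-dihydro-1-benzofuran, via (3,5-dimethoxyphenyl)zinc chloride 13 (not isolated)
Conditions: 12, ZnCl2, THF, 0 °C; then 11, Fe(acac)3 (10 mol%), dppBz (12 mol%), THF/toluene, rt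
Reagents that add atoms: none
Why: Iron-catalysed decarboxylative Negishi-type arylation of a redox-active ester: single-electron reduction and loss of CO2 give the planar C3 benzylic radical, which is arylated on the face anti to the C2 aryl group (substrate control, trans), while the electron-rich aryl bromide is not activated by iron at room temperature.

Step 10
Reactants: 14; 11
Product: 17 (2S,3S)-6-bromo-3-[(2S,3S)-3-(3,5-dimethoxyphenyl)-4-methoxy-2-(4-methoxyphenyl)-2,3-dihydro-1-benzofuran-6-yl]-4-methoxy-2-(4-methoxyphenyl)-2,3-dihydro-1-benzofuran, via arylmagnesium bromide 15 (not isolated), via arylzinc chloride 16 (not isolated)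
Conditions: 14, Mg, LiCl, THF, rt, decanted from excess Mg; ZnCl2, 0 °C; then 11, Fe(acac)3 (20 mol%), dppBz (24 mol%), THF/toluene, rt
Reagents that add atoms: none
Why: A low-valent aryl–iron species formed from 16 reduces the tetrachlorophthalimide ester of 11 by single-electron transfer; fragmentation with loss of CO2 and the phthalimide anion gives the C3 benzylic radical of the upper ring, which recombines with aryl–iron, and reductive elimination forges the C3–C6' bond. The closest known reaction type is the Fe- or Ni-catalysed coupling of secondary N-acyloxyphthalimides with arylzinc reagents, together with Ni/arylzinc arylation of secondary benzylic electrophiles. No ring is closed in this step. The new C3 stereocentre is controlled by the existing C2 stereocentre: the radical is planar and the large aryl group is delivered anti to the C2 4-methoxyphenyl group, giving the trans (2S,3S) ring. The step needs chemoselectivity for the redox-active ester over the aryl bromides of 11 and 17, which iron does not insert into at room temperature, and radical capture faster than β-scission of the C2–O bond or oxidation and proton loss to the 2-arylbenzofuran; poor overlap of the ring C2–O bond with the radical and fast capture by iron should secure this. Because both partners are enantioenriched in the same sense, the minor enantiomers should end mainly in a separable hetero-diastereomer, so the coupling is expected to raise enantiopurity.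

Step 11
Reactants: 17; 18 2,4-dimethoxystyrene
Product: 19 (2S,3S)-3-[(2S,3S)-3-(3,5-dimethoxyphenyl)-4-methoxy-2-(4-methoxyphenyl)-2,3-dihydro-1-benzofuran-6-yl]-6-[(E)-2-(2,4-dimethoxyphenyl)ethenyl]-4-methoxy-2-(4-methoxyphenyl)-2,3-dihydro-1-benzofuran
Conditions: Pd(OAc)2, P(o-tol)3, K2CO3, DMF, 110 °C
Reagents that add atoms: none
Why: Mizoroki–Heck reaction at the only C–Br bond of 17; syn insertion and syn β-hydride elimination give the (E)-stilbene.

Step 12
Reactants: 19
Product: 20 target compound CNP0186204.1 (2S,3S,2'S,3'S octaphenol)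
Conditions: BBr3, CH2Cl2, −78 °C to rt; then MeOH/H2O
Reagents that add atoms: none
Why: Lewis-acid cleavage of the eight aryl methyl ethers (bromide attacks the O-methyl of each borane adduct); the stereocentres are not involved, and the trans rings are the thermodynamic isomers should a benzylic C2–O bond ionise reversibly.

**Compound list**

1 | 4-bromo-2-fluoro-6-methoxybenzaldehyde | COc1cc(Br)cc(F)c1C=O | starting material
2 | 4-methoxybenzyl alcohol | COc1ccc(CO)cc1 | starting material
3 | 4-bromo-2-methoxy-6-[(4-methoxybenzyl)oxy]benzaldehyde | COc1ccc(COc2cc(Br)cc(OC)c2C=O)cc1 | intermediate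
4 | 1-{4-bromo-2-methoxy-6-[(4-methoxybenzyl)oxy]phenyl}-2,2,2-trichloroethanol (racemic) | COc1ccc(COc2cc(Br)cc(OC)c2C(O)C(Cl)(Cl)Cl)cc1 | intermediate
5 | {4-bromo-2-methoxy-6-[(4-methoxybenzyl)oxy]phenyl}acetic acid | COc1ccc(COc2cc(Br)cc(OC)c2CC(=O)O)cc1 | intermediate
6 | methyl {4-bromo-2-methoxy-6-[(4-methoxybenzyl)oxy]phenyl}acetate | COc1ccc(COc2cc(Br)cc(OC)c2CC(=O)OC)cc1 | intermediate
7 | methyl {4-bromo-2-methoxy-6-[(4-methoxybenzyl)oxy]phenyl}(diazo)acetate | COc1ccc(COc2cc(Br)cc(OC)c2C(=[N+]=[N-])C(=O)OC)cc1 | intermediate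
8 | methyl (2S,3R)-6-bromo-4-methoxy-2-(4-methoxyphenyl)-2,3-dihydro-1-benzofuran-3-carboxylate (cis) | COC(=O)[C@H]1[C@@H](c2ccc(OC)cc2)Oc2cc(Br)cc(OC)c21 | intermediate
9 | methyl (2S,3S)-6-bromo-4-methoxy-2-(4-methoxyphenyl)-2,3-dihydro-1-benzofuran-3-carboxylate (trans, not isolated) | COC(=O)[C@@H]1[C@@H](c2ccc(OC)cc2)Oc2cc(Br)cc(OC)c21 | intermediate
10 | (2S,3S)-6-bromo-4-methoxy-2-(4-methoxyphenyl)-2,3-dihydro-1-benzofuran-3-carboxylic acid | OC(=O)[C@@H]1[C@@H](c2ccc(OC)cc2)Oc2cc(Br)cc(OC)c21 | intermediate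
11 | 4,5,6,7-tetrachloro-1,3-dioxoisoindolin-2-yl (2S,3S)-6-bromo-4-methoxy-2-(4-methoxyphenyl)-2,3-dihydro-1-benzofuran-3-carboxylate | O=C(ON1C(=O)c2c(Cl)c(Cl)c(Cl)c(Cl)c2C1=O)[C@@H]1[C@@H](c2ccc(OC)cc2)Oc2cc(Br)cc(OC)c21 | intermediate
12 | (3,5-dimethoxyphenyl)magnesium chloride (THF solution) | COc1cc(OC)cc([Mg]Cl)c1 | starting material
13 | (3,5-dimethoxyphenyl)zinc chloride (not isolated) | COc1cc(OC)cc([Zn]Cl)c1 | intermediate
14 | (2S,3S)-6-bromo-3-(3,5-dimethoxyphenyl)-4-methoxy-2-(4-methoxyphenyl)-2,3-dihydro-1-benzofuran | COc1cc(OC)cc(c1)[C@@H]1[C@@H](c2ccc(OC)cc2)Oc2cc(Br)cc(OC)c21 | intermediate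
15 | [(2S,3S)-3-(3,5-dimethoxyphenyl)-4-methoxy-2-(4-methoxyphenyl)-2,3-dihydro-1-benzofuran-6-yl]magnesium bromide (not isolated) | COc1cc(OC)cc(c1)[C@@H]1[C@@H](c2ccc(OC)cc2)Oc2cc([Mg]Br)cc(OC)c21 | intermediate
16 | [(2S,3S)-3-(3,5-dimethoxyphenyl)-4-methoxy-2-(4-methoxyphenyl)-2,3-dihydro-1-benzofuran-6-yl]zinc chloride (not isolated) | COc1cc(OC)cc(c1)[C@@H]1[C@@H](c2ccc(OC)cc2)Oc2cc([Zn]Cl)cc(OC)c21 | intermediate
17 | (2S,3S)-6-bromo-3-[(2S,3S)-3-(3,5-dimethoxyphenyl)-4-methoxy-2-(4-methoxyphenyl)-2,3-dihydro-1-benzofuran-6-yl]-4-methoxy-2-(4-methoxyphenyl)-2,3-dihydro-1-benzofuran | COc1cc(OC)cc(c1)[C@@H]1[C@@H](c2ccc(OC)cc2)Oc2cc(cc(OC)c21)[C@@H]1[C@@H](c2ccc(OC)cc2)Oc2cc(Br)cc(OC)c21 | intermediate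
18 | 2,4-dimethoxystyrene (1-ethenyl-2,4-dimethoxybenzene) | C=Cc1ccc(OC)cc1OC | starting material
19 | octa-O-methyl ether of the target, (2S,3S)-3-[(2S,3S)-3-(3,5-dimethoxyphenyl)-4-methoxy-2-(4-methoxyphenyl)-2,3-dihydro-1-benzofuran-6-yl]-6-[(E)-2-(2,4-dimethoxyphenyl)ethenyl]-4-methoxy-2-(4-methoxyphenyl)-2,3-dihydro-1-benzofuran | COc1cc(OC)cc(c1)[C@@H]1[C@@H](c2ccc(OC)cc2)Oc2cc(cc(OC)c21)[C@@H]1[C@@H](c2ccc(OC)cc2)Oc2cc(/C=C/c3ccc(OC)cc3OC)cc(OC)c21 | intermediate
20 | CNP0186204.1, all four ring stereocentres S, both dihydrofuran rings trans | Oc1ccc([C@H]2Oc3cc(/C=C/c4ccc(O)cc4O)cc(O)c3[C@@H]2c2cc(O)c3c(c2)O[C@H](c2ccc(O)cc2)[C@H]3c2cc(O)cc(O)c2)cc1 | target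

**Step count.** Total: 12 steps. Longest linear sequence: 12 steps (steps 1–12; ester 11 is used in both step 9 and step 10).

**Steps most likely to fail**

1. Step 10 (the same concerns apply to its rehearsal, step 9). The electron-rich C3 benzylic radical may be lost before aryl transfer by oxidation and proton loss or β-hydride elimination to the aromatic 2-arylbenzofuran, by reduction, or by dimerisation. Facial selectivity at C3 may also be incomplete. Fallback, setting out from 14 (with aldehyde 3) and returning at 17: bromide 14 is lithiated (t-BuLi, THF, −78 °C) and added to aldehyde 3 to give the diaryl carbinol F1 as an epimer mixture. Dess–Martin oxidation gives the diaryl ketone F2, and hydrazine hydrate (EtOH, AcOH, sealed tube) gives the hydrazone F3. MnO2 oxidation gives the diaryldiazomethane F4, which is treated directly with a chiral Rh(II) carboxylate (Rh2(PTAD)4, antipode chosen for 3S). The donor/donor carbene inserts into the 4-methoxybenzylic C–H bond and should give the cis-(2R,3S) dihydrobenzofuran F5. Brief acid treatment (TFA, CH2Cl2, 0 °C) epimerises C2 through reversible ionisation of the benzylic C2–O bond and should give the trans compound 17.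

2. Step 6. The carbene carbon is flanked by two ortho alkoxy groups, which twists the aryl ring and may erode the enantio-induction of the catalyst. Fallback, setting out from 5 and returning at 10: acid 5 is esterified (DCC, DMAP) with (S)-2-hydroxy-1-(pyrrolidin-1-yl)propan-1-one to give the lactamide ester F6 (the antipode of the auxiliary is used if that is the matched one for 2S). Diazo transfer (p-ABSA, DBU) gives the diazo ester F7. C–H insertion catalysed by the matched enantiomer of Rh2(DOSP)4 under double stereodifferentiation gives the dihydrobenzofuran ester F8, which is brought to one diastereomer by chromatography or crystallisation. Saponification (LiOH, aqueous THF, after methoxide equilibration) gives acid 10.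

3. Step 12. Under BBr3/HBr the electron-rich stilbene may be protonated and cyclise or oligomerise, and ionisation of the benzylic C2–O bonds may trigger Friedel–Crafts side reactions, all across eight cleavages in one operation. Fallback, setting out from 17 and returning at 20: bromide 17, which has no alkene, is demethylated with BBr3 to the hexaphenol bromide F9 and silylated (TBSCl, imidazole, DMF) to the hexakis-TBS ether F10. Purchased 2,4-dihydroxybenzaldehyde is silylated to 2,4-bis(tert-butyldimethylsilyloxy)benzaldehyde F11 and methylenated (Ph3P=CH2) to 2,4-bis(tert-butyldimethylsilyloxy)styrene F12. Heck coupling of F10 with F12 (Pd2(dba)3, P(t-Bu)3, Cy2NMe, dioxane, 90 °C) gives the octa-TBS stilbene F13. Buffered fluoride (Et3N·3HF, THF, rt) then releases 20 under mild, non-acidic conditions.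

**Further compounds**

F1 | step 10 | {4-bromo-2-methoxy-6-[(4-methoxybenzyl)oxy]phenyl}[(2S,3S)-3-(3,5-dimethoxyphenyl)-4-methoxy-2-(4-methoxyphenyl)-2,3-dihydro-1-benzofuran-6-yl]methanol (carbinol epimers) | COc1cc(OC)cc(c1)[C@@H]1[C@@H](c2ccc(OC)cc2)Oc2cc(cc(OC)c21)C(O)c1c(OC)cc(Br)cc1OCc1ccc(OC)cc1
F2 | step 10 | {4-bromo-2-methoxy-6-[(4-methoxybenzyl)oxy]phenyl}[(2S,3S)-3-(3,5-dimethoxyphenyl)-4-methoxy-2-(4-methoxyphenyl)-2,3-dihydro-1-benzofuran-6-yl]methanone | COc1cc(OC)cc(c1)[C@@H]1[C@@H](c2ccc(OC)cc2)Oc2cc(cc(OC)c21)C(=O)c1c(OC)cc(Br)cc1OCc1ccc(OC)cc1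
F3 | step 10 | hydrazone of ketone F2 | COc1cc(OC)cc(c1)[C@@H]1[C@@H](c2ccc(OC)cc2)Oc2cc(cc(OC)c21)C(=NN)c1c(OC)cc(Br)cc1OCc1ccc(OC)cc1
F4 | step 10 | diaryldiazomethane from F3 | COc1cc(OC)cc(c1)[C@@H]1[C@@H](c2ccc(OC)cc2)Oc2cc(cc(OC)c21)C(=[N+]=[N-])c1c(OC)cc(Br)cc1OCc1ccc(OC)cc1
F5 | step 10 | (2R,3S)-6-bromo-3-[(2S,3S)-3-(3,5-dimethoxyphenyl)-4-methoxy-2-(4-methoxyphenyl)-2,3-dihydro-1-benzofuran-6-yl]-4-methoxy-2-(4-methoxyphenyl)-2,3-dihydro-1-benzofuran (cis upper ring) | COc1cc(OC)cc(c1)[C@@H]1[C@@H](c2ccc(OC)cc2)Oc2cc(cc(OC)c21)[C@@H]1[C@H](c2ccc(OC)cc2)Oc2cc(Br)cc(OC)c21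
F6 | step 6 | (S)-1-oxo-1-(pyrrolidin-1-yl)propan-2-yl {4-bromo-2-methoxy-6-[(4-methoxybenzyl)oxy]phenyl}acetate | COc1ccc(COc2cc(Br)cc(OC)c2CC(=O)O[C@@H](C)C(=O)N2CCCC2)cc1
F7 | step 6 | (S)-1-oxo-1-(pyrrolidin-1-yl)propan-2-yl {4-bromo-2-methoxy-6-[(4-methoxybenzyl)oxy]phenyl}(diazo)acetate | COc1ccc(COc2cc(Br)cc(OC)c2C(=[N+]=[N-])C(=O)O[C@@H](C)C(=O)N2CCCC2)cc1
F8 | step 6 | (S)-1-oxo-1-(pyrrolidin-1-yl)propan-2-yl (2S,3S)-6-bromo-4-methoxy-2-(4-methoxyphenyl)-2,3-dihydro-1-benzofuran-3-carboxylate | C[C@H](OC(=O)[C@@H]1[C@@H](c2ccc(OC)cc2)Oc2cc(Br)cc(OC)c21)C(=O)N1CCCC1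
F9 | step 12 | hexaphenol bromide, (2S,3S)-6-bromo-3-[(2S,3S)-3-(3,5-dihydroxyphenyl)-4-hydroxy-2-(4-hydroxyphenyl)-2,3-dihydro-1-benzofuran-6-yl]-2-(4-hydroxyphenyl)-2,3-dihydro-1-benzofuran-4-ol | Oc1cc(O)cc(c1)[C@@H]1[C@@H](c2ccc(O)cc2)Oc2cc(cc(O)c21)[C@@H]1[C@@H](c2ccc(O)cc2)Oc2cc(Br)cc(O)c21
F10 | step 12 | hexakis(tert-butyldimethylsilyl) ether of F9 | CC(C)(C)[Si](C)(C)Oc1cc(O[Si](C)(C)C(C)(C)C)cc(c1)[C@@H]1[C@@H](c2ccc(O[Si](C)(C)C(C)(C)C)cc2)Oc2cc(cc(O[Si](C)(C)C(C)(C)C)c21)[C@@H]1[C@@H](c2ccc(O[Si](C)(C)C(C)(C)C)cc2)Oc2cc(Br)cc(O[Si](C)(C)C(C)(C)C)c21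
F11 | step 12 | 2,4-bis(tert-butyldimethylsilyloxy)benzaldehyde | CC(C)(C)[Si](C)(C)Oc1ccc(C=O)c(O[Si](C)(C)C(C)(C)C)c1
F12 | step 12 | 2,4-bis(tert-butyldimethylsilyloxy)styrene | CC(C)(C)[Si](C)(C)Oc1ccc(C=C)c(O[Si](C)(C)C(C)(C)C)c1
F13 | step 12 | octakis(tert-butyldimethylsilyl) ether of the target | CC(C)(C)[Si](C)(C)Oc1cc(O[Si](C)(C)C(C)(C)C)cc(c1)[C@@H]1[C@@H](c2ccc(O[Si](C)(C)C(C)(C)C)cc2)Oc2cc(cc(O[Si](C)(C)C(C)(C)C)c21)[C@@H]1[C@@H](c2ccc(O[Si](C)(C)C(C)(C)C)cc2)Oc2cc(/C=C/c3ccc(O[Si](C)(C)C(C)(C)C)cc3O[Si](C)(C)C(C)(C)C)cc(O[Si](C)(C)C(C)(C)C)c21
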